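**Strategy.** In prostanoid numbering, the cyclopentenone is cut into a three-carbon piece (carbonyl C9, C10, C11) and a two-carbon piece (C8, C12). A Brook rearrangement-mediated (3+2) annulation joins the kinetic lithium enolate of a methyl ketone bearing a chiral dioxolane to a β-phenylthio acryloylsilane: enolate carbon C8 adds to the acylsilane carbon C9, the silyl shift unmasks a siloxyallyl anion, and its terminus C11 closes onto ketone carbon C12. The step exploits the 4-oxygenated cyclopent-2-enone ring, in which the tertiary carbinol C12 is a latent ketone and C8 its α-carbon. The dioxolane sorts the C12 configuration and later becomes the aldehyde for the Z-olefin; allylation and cross-metathesis add the ester chain.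

Key step: step 6

Remark on numbering: C1 is the ester carbon, C4 the acetoxy carbinol of the chain, C8 the ring CH, C9 the ring C=O, C10=C11 the ring alkene, C12 the acetoxy-bearing ring carbon, C13–C20 the octenyl chain.
Assumption: the sense of the 1,3-induction in step 6 is taken from the lithium chelate model; the route does not rest on its size, because the C12 epimer is a diastereomer that is removed in step 7.

Step 1
Reactants: 1 methyl 2-[(4R)-2,2-dimethyl-1,3-dioxolan-4-yl]acetate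
Product: 2 2-[(4R)-2,2-dimethyl-1,3-dioxolan-4-yl]-N-methoxy-N-methylacetamide
Conditions: MeNH(OMe)·HCl, i-PrMgCl, THF, −20 °C
Reagents that add atoms: N,O-dimethylhydroxylamine hydrochloride, CNOC.Cl
Why: Aminolysis of the ester by the chloromagnesium amide (Weinreb amide formation) runs at low temperature and leaves the acetonide and its stereocentre untouched.

Step 2
Reactants: 2 2-[(4R)-2,2-dimethyl-1,3-dioxolan-4-yl]-N-methoxy-N-methylacetamide
Product: 3 1-[(4R)-2,2-dimethyl-1,3-dioxolan-4-yl]propan-2-one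
Conditions: MeMgBr, THF, 0 °C; aq. NH4Cl
Reagents that add atoms: methylmagnesium bromide, C[Mg]Br
Why: Weinreb ketone synthesis, in which the chelated tetrahedral intermediate stops the addition at the ketone stage.

Step 3
Reactants: 4 1-methoxypropa-1,2-diene (methoxyallene)
Product: 7 1-[tert-butyl(dimethyl)silyl]prop-2-en-1-one, via 1-lithio-1-methoxyallene 5 (not isolated), via silylated methoxyallene 6 (not isolated)
Conditions: n-BuLi, THF, −78 °C; t-BuMe2SiCl, −78 °C → rt; then 1 M aq. HCl, THF, 0 °C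
Reagents that add atoms: tert-butyldimethylsilyl chloride, CC(C)(C)[Si](C)(C)Cl; water, O
Why: α-Lithiation of the allenyl ether, C-silylation and acid hydrolysis of the 1-silyl enol ether unmask the α,β-unsaturated acylsilane (alkoxyallene as acyl anion equivalent).

Step 4
Reactants: 7 1-[tert-butyl(dimethyl)silyl]prop-2-en-1-one
Product: 8 1-[tert-butyl(dimethyl)silyl]-3-(phenylsulfanyl)propan-1-one
Conditions: PhSH, Et3N (cat.), CH2Cl2, 0 °C
Reagents that add atoms: thiophenol, Sc1ccccc1
Why: Base-catalysed thia-Michael addition to the enoylsilane.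

Step 5
Reactants: 8 1-[tert-butyl(dimethyl)silyl]-3-(phenylsulfanyl)propan-1-one
Product: 10 (2E)-1-[tert-butyl(dimethyl)silyl]-3-(phenylsulfanyl)prop-2-en-1-one, via α-chloro sulfide 9 (not isolated)
Conditions: N-chlorosuccinimide, CH2Cl2, 0 °C → rt; then Et3N, rt
Reagents that add atoms: none
Why: α-Chlorination of the sulfide through the chlorosulfonium ion (Pummerer-type) and dehydrochlorination give the conjugated vinyl sulfide as the more stable E isomer.

Step 6
Reactants: 3 1-[(4R)-2,2-dimethyl-1,3-dioxolan-4-yl]propan-2-one; 10 (2E)-1-[tert-butyl(dimethyl)silyl]-3-(phenylsulfanyl)prop-2-en-1-one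
Product: 15 tert-butyl({(4S)-4-{[(4R)-2,2-dimethyl-1,3-dioxolan-4-yl]methyl}-3-(phenylsulfanyl)-4-[(triethylsilyl)oxy]cyclopent-1-en-1-yl}oxy)dimethylsilane, via lithium enolate 11 (not isolated), via α-silyl alkoxide 12 (not isolated), via siloxyallyl lithium 13 (not isolated), via lithium cyclopentenolate 14 (not isolated)
Conditions: LiN(i-Pr)2, THF, −80 °C; 10, −80 → −30 °C; Et3SiOTf, 2,6-lutidine, −78 → 0 °C
Reagents that add atoms: triethylsilyl trifluoromethanesulfonate, CC[Si](CC)(CC)OS(=O)(=O)C(F)(F)F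
Why: The kinetic methyl enolate 11 adds to the highly electrophilic acylsilane carbonyl to give α-silyl alkoxide 12, whose 1,2-Brook (C→O) silyl shift is driven by formation of the sulfur-stabilised siloxyallyl anion 13, and 13 attacks the internal ketone through its thio-bearing terminus to give 14, so the C8–C9 and C11–C12 bonds form in one flask. This is the Brook rearrangement-mediated (3+2) annulation of β-heteroatom-substituted acryloylsilanes with lithium enolates of alkyl methyl ketones. The five-membered ring closes by 5-exo-trig addition of the allyl anion terminus to the C12 carbonyl. The tertiary carbinol C12 is set by 1,3-induction from the dioxolane stereocentre: in a lithium chelate between the ketone oxygen and the proximal acetal oxygen the nucleophile should enter anti to the dioxolane ring carbon, giving the 1,3-anti carbinol drawn, while the sulfur-bearing centre follows from the E geometry of 10 and is erased in step 7. The step needs 1,2-addition at the acyl carbon rather than addition–elimination at the thio-substituted carbon, which the acylsilane electrophilicity at −80 °C should secure, and enolisation at the methyl group, which LiN(i-Pr)2 under kinetic control should secure. The lithium alkoxide is capped in situ as the triethylsilyl ether so that later base cannot open the ring by retro-aldol cleavage.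

Step 7
Reactants: 15 tert-butyl({(4S)-4-{[(4R)-2,2-dimethyl-1,3-dioxolan-4-yl]methyl}-3-(phenylsulfanyl)-4-[(triethylsilyl)oxy]cyclopent-1-en-1-yl}oxy)dimethylsilane
Product: 18 (4S)-4-{[(4R)-2,2-dimethyl-1,3-dioxolan-4-yl]methyl}-4-[(triethylsilyl)oxy]cyclopent-2-en-1-one, via β-keto sulfide 16 (not isolated), via sulfoxide 17 (not isolated)
Conditions: Bu4NF, AcOH, THF, −20 °C; then mCPBA, −78 °C; then Et3N, −78 °C → rt; chromatography
Reagents that add atoms: none
Why: Buffered fluoride cleaves only the silyl enol ether (the tertiary triethylsilyl ether is far slower), the β-keto sulfide is oxidised at sulfur and the β-keto sulfoxide loses benzenesulfenate by E1cB elimination to give the enone, at which stage the C4 epimer from the minor face attack of step 6 is a diastereomer that should be removable by chromatography.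

Step 8
Reactants: 18 (4S)-4-{[(4R)-2,2-dimethyl-1,3-dioxolan-4-yl]methyl}-4-[(triethylsilyl)oxy]cyclopent-2-en-1-one
Product: 20 (4R,5R)-4-{[(4R)-2,2-dimethyl-1,3-dioxolan-4-yl]methyl}-5-(prop-2-en-1-yl)-4-[(triethylsilyl)oxy]cyclopent-2-en-1-one, via lithium dienolate 19 (not isolated)
Conditions: LiN(i-Pr)2, THF, −78 °C; allyl iodide, DMPU, −78 → −40 °C; then DBU, CH2Cl2, rt
Reagents that add atoms: allyl iodide (3-iodoprop-1-ene), C=CCI
Why: Kinetic α′-deprotonation gives the cross-conjugated dienolate (the quaternary C4 leaves no γ-hydrogen), enolate C-alkylation installs C7, and DBU equilibration of the epimerisable C5 (C8 of the target) should favour the allyl group trans to the dioxolanylmethyl arm and cis to the siloxy group.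

Step 9
Reactants: 21 (5S)-5-(hydroxymethyl)oxolan-2-one
Product: 22 (2S)-5-oxooxolane-2-carbaldehyde
Conditions: Dess–Martin periodinane, NaHCO3, CH2Cl2, 0 °C → rt
Reagents that add atoms: none
Why: Neutral Dess–Martin oxidation gives the aldehyde without epimerising the adjacent oxygenated stereocentre.

Step 10
Reactants: 22 (2S)-5-oxooxolane-2-carbaldehyde
Product: 23 (5S)-5-ethenyloxolan-2-one
Conditions: Ph3PCH3Br, KN(SiMe3)2, THF, 0 °C; then 22, −78 → 0 °C
Reagents that add atoms: methyltriphenylphosphonium bromide, C[P+](c1ccccc1)(c1ccccc1)c1ccccc1.[Br-]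
Why: Wittig methylenation at low temperature should convert the aldehyde faster than the basic ylide can epimerise the α-stereocentre.

Step 11
Reactants: 23 (5S)-5-ethenyloxolan-2-one
Product: 26 methyl (4S)-4-(acetyloxy)hex-5-enoate, via potassium carboxylate 24 (not isolated), via hydroxy ester 25 (not isolated)
Conditions: KOH (1 equiv), MeOH–H2O, 0 °C, evaporate; MeI, DMF, 0 °C; then Ac2O, pyridine, DMAP (cat.), 0 °C → rt
Reagents that add atoms: potassium hydroxide, [K+].[OH-]; iodomethane, CI; acetic anhydride, CC(=O)OC(C)=O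
Why: Saponification opens the lactone, O-alkylation of the carboxylate gives the methyl ester under non-lactonising conditions, and immediate acetylation traps the allylic alcohol before it can close again, all without touching the stereocentre.

Step 12
Reactants: 20 (4R,5R)-4-{[(4R)-2,2-dimethyl-1,3-dioxolan-4-yl]methyl}-5-(prop-2-en-1-yl)-4-[(triethylsilyl)oxy]cyclopent-2-en-1-one; 26 methyl (4S)-4-(acetyloxy)hex-5-enoate
Product: 27 methyl (4S,5E)-4-(acetyloxy)-7-[(1R,5R)-5-{[(4R)-2,2-dimethyl-1,3-dioxolan-4-yl]methyl}-2-oxo-5-[(triethylsilyl)oxy]cyclopent-3-en-1-yl]hept-5-enoate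
Conditions: second-generation Hoveyda–Grubbs catalyst RuCl2(H2IMes)(=CH-C6H4-2-O-i-Pr) (5 mol %), 1,4-benzoquinone (10 mol %), 26 (3 equiv), CH2Cl2, 40 °C
Reagents that add atoms: none
Why: Olefin cross-metathesis between the terminal allyl group and an excess of the secondary allylic acetate should give the E-alkene under thermodynamic control, with benzoquinone suppressing allyl-to-propenyl isomerisation and the electron-poor ring alkene staying inert; it is run before the Z-olefin exists so that no ring-closing metathesis between the two arms can occur.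

Step 13
Reactants: 27 methyl (4S,5E)-4-(acetyloxy)-7-[(1R,5R)-5-{[(4R)-2,2-dimethyl-1,3-dioxolan-4-yl]methyl}-2-oxo-5-[(triethylsilyl)oxy]cyclopent-3-en-1-yl]hept-5-enoate
Product: 28 methyl (4S,5E)-4-(acetyloxy)-7-[(1R,5R)-2-oxo-5-(2-oxoethyl)-5-[(triethylsilyl)oxy]cyclopent-3-en-1-yl]hept-5-enoate
Conditions: H5IO6, EtOAc, 0 °C → rt
Reagents that add atoms: none
Why: Periodic acid hydrolyses the terminal acetonide and cleaves the freed 1,2-diol in one flask (glycol cleavage), which excises the auxiliary stereocentre and leaves the β-siloxy aldehyde.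

Step 14
Reactants: 28 methyl (4S,5E)-4-(acetyloxy)-7-[(1R,5R)-2-oxo-5-(2-oxoethyl)-5-[(triethylsilyl)oxy]cyclopent-3-en-1-yl]hept-5-enoate
Product: 29 methyl (4S,5E)-4-(acetyloxy)-7-{(1R,5R)-5-[(2Z)-oct-2-en-1-yl]-2-oxo-5-[(triethylsilyl)oxy]cyclopent-3-en-1-yl}hept-5-enoate
Conditions: n-C6H13PPh3Br, NaN(SiMe3)2, THF, 0 °C; then 28, −78 → −40 °C
Reagents that add atoms: hexyltriphenylphosphonium bromide, CCCCCC[P+](c1ccccc1)(c1ccccc1)c1ccccc1.[Br-]
Why: Wittig olefination with a salt-free non-stabilised ylide is Z-selective for aliphatic aldehydes, and at −78 °C the aldehyde should react well before the enone carbonyl, the esters or the C8–H.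

Step 15
Reactants: 29 methyl (4S,5E)-4-(acetyloxy)-7-{(1R,5R)-5-[(2Z)-oct-2-en-1-yl]-2-oxo-5-[(triethylsilyl)oxy]cyclopent-3-en-1-yl}hept-5-enoate
Product: 30 methyl (4S,5E)-4-(acetyloxy)-7-{(1R,5R)-5-hydroxy-5-[(2Z)-oct-2-en-1-yl]-2-oxocyclopent-3-en-1-yl}hept-5-enoate
Conditions: HF·pyridine, pyridine, THF, 0 °C → rt
Reagents that add atoms: none
Why: Fluoride-mediated Si–O cleavage under buffered acidic conditions frees the tertiary alcohol without base, so the allylic acetate, the ester and the epimerisable C8 are left alone.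

Step 16
Reactants: 30 methyl (4S,5E)-4-(acetyloxy)-7-{(1R,5R)-5-hydroxy-5-[(2Z)-oct-2-en-1-yl]-2-oxocyclopent-3-en-1-yl}hept-5-enoate
Product: 31 methyl (4S,5E)-4-(acetyloxy)-7-{(1R,5R)-5-(acetyloxy)-5-[(2Z)-oct-2-en-1-yl]-2-oxocyclopent-3-en-1-yl}hept-5-enoate (CNP0171642.3)
Conditions: Ac2O, Sc(OTf)3 (2 mol %), MeCN, −20 °C
Reagents that add atoms: acetic anhydride, CC(=O)OC(C)=O
Why: Sc(OTf)3-catalysed acylation acetylates hindered tertiary alcohols at low temperature without a base, which avoids base-induced loss of the new acetate through enolisation at C8.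

**Compound list**

1 | methyl 2-[(4R)-2,2-dimethyl-1,3-dioxolan-4-yl]acetate | COC(=O)C[C@@H]1COC(C)(C)O1 | starting material
2 | 2-[(4R)-2,2-dimethyl-1,3-dioxolan-4-yl]-N-methoxy-N-methylacetamide | CON(C)C(=O)C[C@@H]1COC(C)(C)O1 | intermediate
3 | 1-[(4R)-2,2-dimethyl-1,3-dioxolan-4-yl]propan-2-one | CC(=O)C[C@@H]1COC(C)(C)O1 | intermediate
4 | 1-methoxypropa-1,2-diene | COC=C=C | starting material
5 | 1-lithio-1-methoxypropa-1,2-diene | COC([Li])=C=C | intermediate
6 | tert-butyl(1-methoxypropa-1,2-dien-1-yl)dimethylsilane | COC(=C=C)[Si](C)(C)C(C)(C)C | intermediate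
7 | 1-[tert-butyl(dimethyl)silyl]prop-2-en-1-one | C=CC(=O)[Si](C)(C)C(C)(C)C | intermediate
8 | 1-[tert-butyl(dimethyl)silyl]-3-(phenylsulfanyl)propan-1-one | O=C(CCSc1ccccc1)[Si](C)(C)C(C)(C)C | intermediate
9 | 1-[tert-butyl(dimethyl)silyl]-3-chloro-3-(phenylsulfanyl)propan-1-one | O=C(CC(Cl)Sc1ccccc1)[Si](C)(C)C(C)(C)C | intermediate
10 | (2E)-1-[tert-butyl(dimethyl)silyl]-3-(phenylsulfanyl)prop-2-en-1-one | O=C(/C=C/Sc1ccccc1)[Si](C)(C)C(C)(C)C | intermediate
11 | lithium 3-[(4R)-2,2-dimethyl-1,3-dioxolan-4-yl]prop-1-en-2-olate | C=C(O[Li])C[C@@H]1COC(C)(C)O1 | intermediate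
12 | lithium (1E)-3-[tert-butyl(dimethyl)silyl]-6-[(4R)-2,2-dimethyl-1,3-dioxolan-4-yl]-5-oxo-1-(phenylsulfanyl)hex-1-en-3-olate | O=C(CC(O[Li])(/C=C/Sc2ccccc2)[Si](C)(C)C(C)(C)C)C[C@@H]1COC(C)(C)O1 | intermediate
13 | [3-{[tert-butyl(dimethyl)silyl]oxy}-6-[(4R)-2,2-dimethyl-1,3-dioxolan-4-yl]-5-oxo-1-(phenylsulfanyl)hex-2-en-1-yl]lithium | O=C(CC(O[Si](C)(C)C(C)(C)C)=CC([Li])Sc2ccccc2)C[C@@H]1COC(C)(C)O1 | intermediate
14 | lithium (1S)-4-{[tert-butyl(dimethyl)silyl]oxy}-1-{[(4R)-2,2-dimethyl-1,3-dioxolan-4-yl]methyl}-2-(phenylsulfanyl)cyclopent-3-en-1-olate | CC1(C)OC[C@@H](C[C@@]2(O[Li])C(Sc3ccccc3)C=C(O[Si](C)(C)C(C)(C)C)C2)O1 | intermediate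
15 | tert-butyl({(4S)-4-{[(4R)-2,2-dimethyl-1,3-dioxolan-4-yl]methyl}-3-(phenylsulfanyl)-4-[(triethylsilyl)oxy]cyclopent-1-en-1-yl}oxy)dimethylsilane (sulfur-bearing carbon of either configuration) | CC1(C)OC[C@@H](C[C@@]2(O[Si](CC)(CC)CC)C(Sc3ccccc3)C=C(O[Si](C)(C)C(C)(C)C)C2)O1 | intermediate
16 | (3S)-3-{[(4R)-2,2-dimethyl-1,3-dioxolan-4-yl]methyl}-4-(phenylsulfanyl)-3-[(triethylsilyl)oxy]cyclopentan-1-one | CC1(C)OC[C@@H](C[C@@]2(O[Si](CC)(CC)CC)C(Sc3ccccc3)CC(=O)C2)O1 | intermediate
17 | (3S)-4-(benzenesulfinyl)-3-{[(4R)-2,2-dimethyl-1,3-dioxolan-4-yl]methyl}-3-[(triethylsilyl)oxy]cyclopentan-1-one | CC1(C)OC[C@@H](C[C@@]2(O[Si](CC)(CC)CC)C(S(=O)c3ccccc3)CC(=O)C2)O1 | intermediate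
18 | (4S)-4-{[(4R)-2,2-dimethyl-1,3-dioxolan-4-yl]methyl}-4-[(triethylsilyl)oxy]cyclopent-2-en-1-one | CC1(C)OC[C@@H](C[C@@]2(O[Si](CC)(CC)CC)C=CC(=O)C2)O1 | intermediate
19 | lithium (3R)-3-{[(4R)-2,2-dimethyl-1,3-dioxolan-4-yl]methyl}-3-[(triethylsilyl)oxy]cyclopenta-1,4-dien-1-olate | CC1(C)OC[C@@H](C[C@@]2(O[Si](CC)(CC)CC)C=CC(O[Li])=C2)O1 | intermediate
20 | (4R,5R)-4-{[(4R)-2,2-dimethyl-1,3-dioxolan-4-yl]methyl}-5-(prop-2-en-1-yl)-4-[(triethylsilyl)oxy]cyclopent-2-en-1-one | CC1(C)OC[C@@H](C[C@@]2(O[Si](CC)(CC)CC)C=CC(=O)[C@@H]2CC=C)O1 | intermediate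
21 | (5S)-5-(hydroxymethyl)oxolan-2-one | O=C1CC[C@@H](CO)O1 | starting material
22 | (2S)-5-oxooxolane-2-carbaldehyde | O=C1CC[C@@H](C=O)O1 | intermediate
23 | (5S)-5-ethenyloxolan-2-one | O=C1CC[C@@H](C=C)O1 | intermediate
24 | potassium (4S)-4-hydroxyhex-5-enoate | C=C[C@H](CCC(=O)[O-])O.[K+] | intermediate
25 | methyl (4S)-4-hydroxyhex-5-enoate | C=C[C@H](CCC(=O)OC)O | intermediate
26 | methyl (4S)-4-(acetyloxy)hex-5-enoate | C=C[C@H](CCC(=O)OC)OC(C)=O | intermediate
27 | methyl (4S,5E)-4-(acetyloxy)-7-[(1R,5R)-5-{[(4R)-2,2-dimethyl-1,3-dioxolan-4-yl]methyl}-2-oxo-5-[(triethylsilyl)oxy]cyclopent-3-en-1-yl]hept-5-enoate | CC1(C)OC[C@@H](C[C@@]2(O[Si](CC)(CC)CC)C=CC(=O)[C@@H]2C/C=C/[C@H](CCC(=O)OC)OC(C)=O)O1 | intermediate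
28 | methyl (4S,5E)-4-(acetyloxy)-7-[(1R,5R)-2-oxo-5-(2-oxoethyl)-5-[(triethylsilyl)oxy]cyclopent-3-en-1-yl]hept-5-enoate | O=CC[C@@]1(O[Si](CC)(CC)CC)C=CC(=O)[C@@H]1C/C=C/[C@H](CCC(=O)OC)OC(C)=O | intermediate
29 | methyl (4S,5E)-4-(acetyloxy)-7-{(1R,5R)-5-[(2Z)-oct-2-en-1-yl]-2-oxo-5-[(triethylsilyl)oxy]cyclopent-3-en-1-yl}hept-5-enoate | CCCCC/C=C\C[C@@]1(O[Si](CC)(CC)CC)C=CC(=O)[C@@H]1C/C=C/[C@H](CCC(=O)OC)OC(C)=O | intermediate
30 | methyl (4S,5E)-4-(acetyloxy)-7-{(1R,5R)-5-hydroxy-5-[(2Z)-oct-2-en-1-yl]-2-oxocyclopent-3-en-1-yl}hept-5-enoate | CCCCC/C=C\C[C@@]1(O)C=CC(=O)[C@@H]1C/C=C/[C@H](CCC(=O)OC)OC(C)=O | intermediate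
31 | methyl (4S,5E)-4-(acetyloxy)-7-{(1R,5R)-5-(acetyloxy)-5-[(2Z)-oct-2-en-1-yl]-2-oxocyclopent-3-en-1-yl}hept-5-enoate | CCCCC/C=C\C[C@@]1(OC(C)=O)C=CC(=O)[C@@H]1C/C=C/[C@H](CCC(=O)OC)OC(C)=O | target

**Totals.** Total step count: 16. Longest linear sequence: 11 steps (steps 3, 4, 5, 6, 7, 8, 12, 13, 14, 15, 16).

**Steps most likely to fail**

Step 6. The α-silyl alkoxide may not enter the Brook shift and ring closure cleanly: the enolate can instead add and eliminate at the thio-bearing carbon, the allyl anion can be quenched by proton transfer, or the face selectivity at C12 can be low. The fallback builds the same ring by ring-closing metathesis and sets out from Weinreb amide 2. Vinylmagnesium bromide gives 1-[(4R)-2,2-dimethyl-1,3-dioxolan-4-yl]but-3-en-2-one F1. The Reformatsky reagent from 2-bromo-N-methoxy-N-methylacetamide and Zn adds 1,2 to give the tertiary carbinol amide F2, whose C3 epimers are sorted as diastereomers. Et3SiOTf and 2,6-lutidine give the silyl ether F3, and a second vinylmagnesium bromide addition gives the dienone F4. Ring-closing metathesis with the second-generation Grubbs catalyst RuCl2(PCy3)(H2IMes)(=CHPh) closes the C10=C11 bond, and the fallback comes back to the route at enone 18.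

Step 8. The cross-conjugated lithium dienolate may suffer proton transfer and double alkylation, or may expel the siloxy group. The fallback avoids a free lithium enolate in the C–C bond-forming event and sets out from enone 18. LiN(i-Pr)2 and Me3SiCl give the silyl dienol ether F5, which is allylated with allyl methyl carbonate under Pd2(dba)3·CHCl3 and dppe (zerovalent palladium, Tsuji–Trost-type allylation of a silyl enol ether). After the same DBU equilibration it comes back to the route at 20.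

Step 14. The basic ylide may enolise the ring ketone at C8 (with loss of the siloxy group) or attack the ring carbonyl before the aldehyde is consumed. The fallback takes the ketone out of play during the olefination and sets out from 27. Luche reduction (NaBH4, CeCl3·7H2O, MeOH) gives the allylic alcohol F6 as a mixture at the new carbinol. H5IO6 in EtOAc gives the hydroxy aldehyde F7, and the same Wittig reagent (two equivalents) gives the Z-olefin alcohol F8. Dess–Martin oxidation of the allylic alcohol restores the enone, and the fallback comes back to the route at 29.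

Further compounds
F1 | step 6 | 1-[(4R)-2,2-dimethyl-1,3-dioxolan-4-yl]but-3-en-2-one | C=CC(=O)C[C@@H]1COC(C)(C)O1
F2 | step 6 | (3S)-3-{[(4R)-2,2-dimethyl-1,3-dioxolan-4-yl]methyl}-3-hydroxy-N-methoxy-N-methylpent-4-enamide | CC1(C)OC[C@@H](C[C@@](O)(C=C)CC(=O)N(C)OC)O1
F3 | step 6 | (3S)-3-{[(4R)-2,2-dimethyl-1,3-dioxolan-4-yl]methyl}-N-methoxy-N-methyl-3-[(triethylsilyl)oxy]pent-4-enamide | CC1(C)OC[C@@H](C[C@@](O[Si](CC)(CC)CC)(C=C)CC(=O)N(C)OC)O1
F4 | step 6 | (5S)-5-{[(4R)-2,2-dimethyl-1,3-dioxolan-4-yl]methyl}-5-[(triethylsilyl)oxy]hepta-1,6-dien-3-one | CC1(C)OC[C@@H](C[C@@](O[Si](CC)(CC)CC)(C=C)CC(=O)C=C)O1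
F5 | step 8 | trimethyl({(3R)-3-{[(4R)-2,2-dimethyl-1,3-dioxolan-4-yl]methyl}-3-[(triethylsilyl)oxy]cyclopenta-1,4-dien-1-yl}oxy)silane | CC1(C)OC[C@@H](C[C@@]2(O[Si](CC)(CC)CC)C=CC(O[Si](C)(C)C)=C2)O1
F6 | step 14 | methyl (4S,5E)-4-(acetyloxy)-7-[(1S,5R)-5-{[(4R)-2,2-dimethyl-1,3-dioxolan-4-yl]methyl}-2-hydroxy-5-[(triethylsilyl)oxy]cyclopent-3-en-1-yl]hept-5-enoate | CC1(C)OC[C@@H](C[C@@]2(O[Si](CC)(CC)CC)C=CC(O)[C@@H]2C/C=C/[C@H](CCC(=O)OC)OC(C)=O)O1
F7 | step 14 | methyl (4S,5E)-4-(acetyloxy)-7-[(1S,5R)-2-hydroxy-5-(2-oxoethyl)-5-[(triethylsilyl)oxy]cyclopent-3-en-1-yl]hept-5-enoate | O=CC[C@@]1(O[Si](CC)(CC)CC)C=CC(O)[C@@H]1C/C=C/[C@H](CCC(=O)OC)OC(C)=O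
F8 | step 14 | methyl (4S,5E)-4-(acetyloxy)-7-{(1S,5R)-2-hydroxy-5-[(2Z)-oct-2-en-1-yl]-5-[(triethylsilyl)oxy]cyclopent-3-en-1-yl}hept-5-enoate | CCCCC/C=C\C[C@@]1(O[Si](CC)(CC)CC)C=CC(O)[C@@H]1C/C=C/[C@H](CCC(=O)OC)OC(C)=O
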